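## Retrosynthetic overview

1. The target is a 5-alkyl-3-methyltetronic acid (ring O1, C2 carbonyl, C3 with the methyl group, C4 with the hydroxyl group, C5 stereocentre; side chain C6, C7(Me)=C8 and onward) on a bis-furyl terpenoid chain. Its O1–C2(=O) segment is read as one molecule of carbon dioxide.
2. Last disconnection: C5–H and C6–H, back to the achiral (Z)-C5=C6 ylidene tetronic acid; a tetronate-directed asymmetric hydrogenation sets C5.
3. Key disconnection: O1–C5 and C2–C3 together, back to an acyclic ethyl enynyl ketone plus CO2. The enabling feature is the C3H2–C4(=O)–C5≡C6 array: the only enolisable carbon (C3) and the silver-activatable alkyne carbon (C5) flank the C4 carbonyl and match the electrophilic carbon and nucleophilic oxygen of CO2.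
4. The enynone comes from a dienal (Corey–Fuchs olefination, Weinreb acylation). The chain is 8-oxygenated geranyl acetate, joined at its allylic acetate to a bis-furylmethyl Grignard reagent. The bis-furan comes from a bromofuroate and furan-3-carbaldehyde.
5. Ring order: both furan rings are bought intact and joined through their CH2 bridge first; the butenolide is the only ring that is built, and it is closed in the key step.

Key step: step 12

Assumption: the face selected by the BINAP–ruthenium catalyst on the tetronate substrate is inferred by analogy with (E)-2-methylbut-2-enoic acid; (S)-BINAP is written, and its antipode would be taken if a pilot run showed the opposite sense.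

## Route

Step 1
Reactants: 1 methyl 5-bromofuran-3-carboxylate; 2 furan-3-carbaldehyde
Product: 4 methyl 5-[furan-3-yl(hydroxy)methyl]furan-3-carboxylate (racemic), via furylmagnesium chloride 3 (not isolated)
Conditions: i-PrMgCl·LiCl, THF, −40 °C; then 2, −40 to 0 °C; aq. NH4Cl
Reagents that add atoms: none
Why: Bromine–magnesium exchange at the 2-bromofuran position is fast at −40 °C, where the methyl ester is tolerated, and the heteroaryl Grignard reagent adds 1,2 to the aldehyde (Knochel exchange, Grignard addition); the carbinol centre is racemic and is removed in step 2.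

Step 2
Reactants: 4 methyl 5-[furan-3-yl(hydroxy)methyl]furan-3-carboxylate
Product: 5 methyl 5-(furan-3-ylmethyl)furan-3-carboxylate
Conditions: Et3SiH, TFA, CH2Cl2, −20 to 0 °C
Reagents that add atoms: none
Why: Ionic hydrogenation should work because TFA ionises the doubly furyl-stabilised carbinol and Et3SiH traps the cation with hydride, while the ester-bearing ring is deactivated toward acid-induced oligomerisation at low temperature.

Step 3
Reactants: 5 methyl 5-(furan-3-ylmethyl)furan-3-carboxylate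
Product: 6 [5-(furan-3-ylmethyl)furan-3-yl]methanol
Conditions: LiAlH4, Et2O, 0 °C
Reagents that add atoms: none
Why: Standard LiAlH4 reduction of an ester to the primary alcohol, to which the furan rings and the diheteroarylmethane are inert.

Step 4
Reactants: 6 [5-(furan-3-ylmethyl)furan-3-yl]methanol
Product: 7 4-(chloromethyl)-2-(furan-3-ylmethyl)furan
Conditions: PPh3, CCl4, MeCN, 0 to 25 °C
Reagents that add atoms: carbon tetrachloride, ClC(Cl)(Cl)Cl
Why: The Appel chlorination runs through an alkoxyphosphonium ion under neutral conditions, which avoids the acid that would degrade a furylmethyl chloride.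

Step 5
Reactants: 8 geranyl acetate [(2E)-3,7-dimethylocta-2,6-dien-1-yl acetate]
Product: 9 (2E,6E)-8-hydroxy-3,7-dimethylocta-2,6-dien-1-yl acetate
Conditions: SeO2 (cat.), salicylic acid (cat.), t-BuOOH, CH2Cl2, 25 °C
Reagents that add atoms: tert-butyl hydroperoxide, CC(C)(C)OO (terminal oxidant; the oxygen is passed on by the SeO2 catalyst)
Why: Riley-type allylic oxidation (ene reaction, then [2,3]-sigmatropic shift) selects the (E)-methyl group of the electron-rich terminal trisubstituted alkene, the acetate-deactivated 2,3-alkene reacting more slowly.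

Step 6
Reactants: 9 (2E,6E)-8-hydroxy-3,7-dimethylocta-2,6-dien-1-yl acetate
Product: 10 (2E,6E)-8-[(tert-butyldimethylsilyl)oxy]-3,7-dimethylocta-2,6-dien-1-yl acetate
Conditions: TBSCl, imidazole, DMF, 0 to 25 °C
Reagents that add atoms: tert-butyldimethylsilyl chloride, CC(C)(C)[Si](C)(C)Cl
Why: Standard silylation of a primary allylic alcohol, which masks it for the organometallic coupling.

Step 7
Reactants: 7 4-(chloromethyl)-2-(furan-3-ylmethyl)furan; 10 (2E,6E)-8-[(tert-butyldimethylsilyl)oxy]-3,7-dimethylocta-2,6-dien-1-yl acetate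
Product: 12 tert-butyl{[(2E,6E)-9-[5-(furan-3-ylmethyl)furan-3-yl]-2,6-dimethylnona-2,6-dien-1-yl]oxy}dimethylsilane, via furylmethylmagnesium chloride 11 (not isolated)
Conditions: Mg, THF, 0 °C; then 10, Li2CuCl4 (3 mol %), THF, −30 to 0 °C
Reagents that add atoms: none
Why: Copper-catalysed substitution of an allylic acetate by a Grignard reagent (Fouquet–Schlosser type) should give head-to-tail coupling at the primary carbon with the E-alkene retained, because attack at the other allyl terminus would build a quaternary centre and the silyl ether is not a leaving group.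

Step 8
Reactants: 12 tert-butyl{[(2E,6E)-9-[5-(furan-3-ylmethyl)furan-3-yl]-2,6-dimethylnona-2,6-dien-1-yl]oxy}dimethylsilane
Product: 13 (2E,6E)-9-[5-(furan-3-ylmethyl)furan-3-yl]-2,6-dimethylnona-2,6-dien-1-ol
Conditions: TBAF, THF, 0 to 25 °C
Reagents that add atoms: none
Why: Fluoride-mediated desilylation is selective for the Si–O bond and leaves the alkenes and furans untouched.

Step 9
Reactants: 13 (2E,6E)-9-[5-(furan-3-ylmethyl)furan-3-yl]-2,6-dimethylnona-2,6-dien-1-ol
Product: 14 (2E,6E)-9-[5-(furan-3-ylmethyl)furan-3-yl]-2,6-dimethylnona-2,6-dienal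
Conditions: MnO2 (activated, excess), CH2Cl2, 25 °C
Reagents that add atoms: none
Why: MnO2 oxidises allylic alcohols selectively to enals without E/Z isomerisation or over-oxidation.

Step 10
Reactants: 14 (2E,6E)-9-[5-(furan-3-ylmethyl)furan-3-yl]-2,6-dimethylnona-2,6-dienal
Product: 15 4-[(3E,7E)-10,10-dibromo-4,8-dimethyldeca-3,7,9-trien-1-yl]-2-(furan-3-ylmethyl)furan
Conditions: CBr4, PPh3, Et3N, CH2Cl2, 0 °C
Reagents that add atoms: carbon tetrabromide, BrC(Br)(Br)Br
Why: First stage of the Corey–Fuchs sequence (Wittig reaction of Ph3P=CBr2), with Et3N as buffer so that the furans do not meet HBr.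

Step 11
Reactants: 15 4-[(3E,7E)-10,10-dibromo-4,8-dimethyldeca-3,7,9-trien-1-yl]-2-(furan-3-ylmethyl)furan; 16 N-methoxy-N-methylpropanamide
Product: 18 (6E,10E)-13-[5-(furan-3-ylmethyl)furan-3-yl]-6,10-dimethyltrideca-6,10-dien-4-yn-3-one, via lithium acetylide 17 (not isolated)
Conditions: n-BuLi (2.1 equiv), THF, −78 °C; then 16, −78 to 0 °C; aq. NH4Cl
Reagents that add atoms: none
Why: Second stage of the Corey–Fuchs sequence gives the lithium acetylide, which is acylated only once by the Weinreb amide because the chelated tetrahedral adduct survives until work-up.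

Step 12
Reactants: 18 (6E,10E)-13-[5-(furan-3-ylmethyl)furan-3-yl]-6,10-dimethyltrideca-6,10-dien-4-yn-3-one
Product: 20 (5Z)-5-[(2E,6E)-9-[5-(furan-3-ylmethyl)furan-3-yl]-2,6-dimethylnona-2,6-dien-1-ylidene]-4-hydroxy-3-methylfuran-2(5H)-one, via β-keto carboxylate 19 (not isolated)
Conditions: AgOAc (10 mol %), MTBD (2 equiv), CO2 (1.0 MPa), MeCN, 25 °C; then 1 M aq. KHSO4, 0 °C
Reagents that add atoms: carbon dioxide, O=C=O
Why: MTBD deprotonates the only enolisable position of 18 (the C3 methylene, the other flank of the carbonyl being the alkyne) and the enolate adds to carbon dioxide to give β-keto carboxylate 19, which makes the C2–C3 bond. Silver acetate then π-activates the alkyne, a carboxylate oxygen attacks the alkyne carbon next to the carbonyl anti to silver, which makes the O1–C5 bond, and protodeargentation releases the catalyst. The closest known reaction type is the silver-catalysed carboxylative cyclisation of conjugated ynones with carbon dioxide to 5-ylidene tetronic acids. The butenolide ring closes in the 5-exo-dig mode. No stereocentre is formed, but the anti addition should fix the exocyclic alkene as Z, which defines the substrate geometry for step 13. The step needs C- over O-carboxylation and 5-exo over 6-endo closure (the 4-hydroxy-2-pyranone); the first is secured because O-carboxylation is reversible and the cyclisation drains the C-carboxylate, the second by silver activation, which favours attack at the carbon that gives the five-membered ring.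

Step 13
Reactants: 20 (5Z)-5-[(2E,6E)-9-[5-(furan-3-ylmethyl)furan-3-yl]-2,6-dimethylnona-2,6-dien-1-ylidene]-4-hydroxy-3-methylfuran-2(5H)-one
Product: 21 (5S)-5-[(2E,6E)-9-[5-(furan-3-ylmethyl)furan-3-yl]-2,6-dimethylnona-2,6-dien-1-yl]-4-hydroxy-3-methylfuran-2(5H)-one
Conditions: Ru(OAc)2[(S)-BINAP] (2 mol %), H2 (4 atm), degassed MeOH, 25 °C
Reagents that add atoms: none
Why: Proposed new method: the tetronic acid is a vinylogous carboxylic acid, so its conjugate base should replace acetate on ruthenium and hold the adjacent C5=C6 alkene where the α,β-alkene of an unsaturated carboxylate sits; hydride then adds to C5 through a five-membered ruthenacycle on the face chosen by the BINAP ligand (catalyst control of the new C5 stereocentre), methanol protonates the Ru–C6 bond, and the C7=C8 and C11=C12 alkenes and the furans, which lack this chelation, should stay untouched; the closest known reaction types are the Ru(OAc)2(BINAP) hydrogenation of α,β-unsaturated carboxylic acids, which spares remote trisubstituted alkenes, and the BINAP–ruthenium hydrogenation of exocyclic alkylidene lactones.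

## Compound list

1 | methyl 5-bromofuran-3-carboxylate | COC(=O)c1coc(Br)c1 | starting material
2 | furan-3-carbaldehyde | O=Cc1ccoc1 | starting material
3 | [4-(methoxycarbonyl)furan-2-yl]magnesium chloride | COC(=O)c1coc([Mg]Cl)c1 | intermediate
4 | methyl 5-[furan-3-yl(hydroxy)methyl]furan-3-carboxylate (racemic) | COC(=O)c1coc(C(O)c2ccoc2)c1 | intermediate
5 | methyl 5-(furan-3-ylmethyl)furan-3-carboxylate | COC(=O)c1coc(Cc2ccoc2)c1 | intermediate
6 | [5-(furan-3-ylmethyl)furan-3-yl]methanol | OCc1coc(Cc2ccoc2)c1 | intermediate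
7 | 4-(chloromethyl)-2-(furan-3-ylmethyl)furan | ClCc1coc(Cc2ccoc2)c1 | intermediate
8 | geranyl acetate, (2E)-3,7-dimethylocta-2,6-dien-1-yl acetate | CC(C)=CCC/C(C)=C/COC(C)=O | starting material
9 | (2E,6E)-8-hydroxy-3,7-dimethylocta-2,6-dien-1-yl acetate | OC/C(C)=C/CC/C(C)=C/COC(C)=O | intermediate
10 | (2E,6E)-8-[(tert-butyldimethylsilyl)oxy]-3,7-dimethylocta-2,6-dien-1-yl acetate | CC(C)(C)[Si](C)(C)OC/C(C)=C/CC/C(C)=C/COC(C)=O | intermediate
11 | {[5-(furan-3-ylmethyl)furan-3-yl]methyl}magnesium chloride | Cl[Mg]Cc1coc(Cc2ccoc2)c1 | intermediate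
12 | tert-butyl{[(2E,6E)-9-[5-(furan-3-ylmethyl)furan-3-yl]-2,6-dimethylnona-2,6-dien-1-yl]oxy}dimethylsilane | CC(C)(C)[Si](C)(C)OC/C(C)=C/CC/C(C)=C/CCc1coc(Cc2ccoc2)c1 | intermediate
13 | (2E,6E)-9-[5-(furan-3-ylmethyl)furan-3-yl]-2,6-dimethylnona-2,6-dien-1-ol | OC/C(C)=C/CC/C(C)=C/CCc1coc(Cc2ccoc2)c1 | intermediate
14 | (2E,6E)-9-[5-(furan-3-ylmethyl)furan-3-yl]-2,6-dimethylnona-2,6-dienal | O=C/C(C)=C/CC/C(C)=C/CCc1coc(Cc2ccoc2)c1 | intermediate
15 | 4-[(3E,7E)-10,10-dibromo-4,8-dimethyldeca-3,7,9-trien-1-yl]-2-(furan-3-ylmethyl)furan | BrC(Br)=C/C(C)=C/CC/C(C)=C/CCc1coc(Cc2ccoc2)c1 | intermediate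
16 | N-methoxy-N-methylpropanamide | CCC(=O)N(C)OC | starting material
17 | lithium acetylide of 4-[(3E,7E)-4,8-dimethyldeca-3,7-dien-9-yn-1-yl]-2-(furan-3-ylmethyl)furan | [Li]C#C/C(C)=C/CC/C(C)=C/CCc1coc(Cc2ccoc2)c1 | intermediate
18 | (6E,10E)-13-[5-(furan-3-ylmethyl)furan-3-yl]-6,10-dimethyltrideca-6,10-dien-4-yn-3-one | CCC(=O)C#C/C(C)=C/CC/C(C)=C/CCc1coc(Cc2ccoc2)c1 | intermediate
19 | MTBD-H+ salt of (6E,10E)-13-[5-(furan-3-ylmethyl)furan-3-yl]-2,6,10-trimethyl-3-oxotrideca-6,10-dien-4-ynoate | CC(C([O-])=O)C(=O)C#C/C(C)=C/CC/C(C)=C/CCc1coc(Cc2ccoc2)c1.CN1CCCN2CCC[NH+]=C12 | intermediate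
20 | (5Z)-5-[(2E,6E)-9-[5-(furan-3-ylmethyl)furan-3-yl]-2,6-dimethylnona-2,6-dien-1-ylidene]-4-hydroxy-3-methylfuran-2(5H)-one | CC1=C(O)/C(=C/C(C)=C/CC/C(C)=C/CCc2coc(Cc3ccoc3)c2)OC1=O | intermediate
21 | (5S)-5-[(2E,6E)-9-[5-(furan-3-ylmethyl)furan-3-yl]-2,6-dimethylnona-2,6-dien-1-yl]-4-hydroxy-3-methylfuran-2(5H)-one | CC1=C(O)[C@H](C/C(C)=C/CC/C(C)=C/CCc2coc(Cc3ccoc3)c2)OC1=O | target

## Step count and risks

Total step count: 13. Longest linear sequence: 11 steps (steps 1–4, then 7–13).

**Step 13 (asymmetric hydrogenation).** What may go wrong: hydrogen may be delivered 1,4 across the C5=C6–C7=C8 diene, which moves the side-chain alkene to C6=C7; a second equivalent may saturate the C7=C8 alkene; and the facial selectivity of the tetronate-directed insertion may be poor.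
Fallback, from 13 back to 21, with the stereocentre set by auxiliary-controlled alkylation before the ring is made:
- Alcohol 13 is converted with CBr4/PPh3 (CH2Cl2, 0 °C) into 4-[(3E,7E)-9-bromo-4,8-dimethylnona-3,7-dien-1-yl]-2-(furan-3-ylmethyl)furan F1.
- F1 alkylates the sodium enolate (NaHMDS, THF, −78 to −45 °C) of the known (4R)-4-benzyl-3-{[(4-methoxybenzyl)oxy]acetyl}-1,3-oxazolidin-2-one, anti to the benzyl group (Evans alkylation), to give (4R)-4-benzyl-3-[(2S,4E,8E)-11-[5-(furan-3-ylmethyl)furan-3-yl]-2-[(4-methoxybenzyl)oxy]-4,8-dimethylundeca-4,8-dienoyl]-1,3-oxazolidin-2-one F2.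
- MeOMgBr in MeOH exchanges the auxiliary to give methyl (2S,4E,8E)-11-[5-(furan-3-ylmethyl)furan-3-yl]-2-[(4-methoxybenzyl)oxy]-4,8-dimethylundeca-4,8-dienoate F3.
- DDQ in buffered CH2Cl2/water at 0 °C frees methyl (2S,4E,8E)-11-[5-(furan-3-ylmethyl)furan-3-yl]-2-hydroxy-4,8-dimethylundeca-4,8-dienoate F4.
- Propanoyl chloride/pyridine gives methyl (2S,4E,8E)-11-[5-(furan-3-ylmethyl)furan-3-yl]-4,8-dimethyl-2-(propanoyloxy)undeca-4,8-dienoate F5.
- Dieckmann cyclisation (LiHMDS, THF, −78 °C) closes the tetronic acid and gives 21.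

**Step 12 (key step).** What may go wrong: closure in the 6-endo-dig mode to the isomeric 4-hydroxy-2-pyranone, loss of carbon dioxide from the β-keto carboxylate before cyclisation, and conjugate addition of the amidine base to the ynone.
Fallback, from 14 back to 20, building the C5=C6 bond by aldol condensation on a preformed tetronate:
- The C5 lithium anion (LDA, THF, −78 °C) of the known 4-methoxy-3-methylfuran-2(5H)-one adds to enal 14 to give 5-{(2E,6E)-9-[5-(furan-3-ylmethyl)furan-3-yl]-1-hydroxy-2,6-dimethylnona-2,6-dien-1-yl}-4-methoxy-3-methylfuran-2(5H)-one F6 as a diastereomer mixture.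
- MsCl/Et3N, then DBU, eliminates to (5Z)-5-[(2E,6E)-9-[5-(furan-3-ylmethyl)furan-3-yl]-2,6-dimethylnona-2,6-dien-1-ylidene]-4-methoxy-3-methylfuran-2(5H)-one F7.
- n-PrSLi in HMPA at 25 °C removes the O-methyl group and gives 20.

**Step 7 (Grignard coupling).** What may go wrong: Wurtz-type homocoupling while the furylmethyl Grignard reagent forms, acyl attack on the acetate, and bond formation at the furan ring carbon next to the CH2MgCl group instead of at the exocyclic carbon.
Fallback, from 10 (with 7) back to 12, by sulfone-anion alkylation: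
- Pd(PPh3)4 and PhSO2Na in THF/MeOH convert acetate 10 into tert-butyl{[(2E,6E)-2,6-dimethyl-8-(phenylsulfonyl)octa-2,6-dien-1-yl]oxy}dimethylsilane F8.
- The anion of F8 (n-BuLi, THF, −78 °C) is alkylated by chloride 7 to give tert-butyl{[(2E,6E)-9-[5-(furan-3-ylmethyl)furan-3-yl]-2,6-dimethyl-8-(phenylsulfonyl)nona-2,6-dien-1-yl]oxy}dimethylsilane F9 (racemic).
- Reductive desulfonylation with PdCl2(dppp) (cat.) and LiBHEt3 in THF at 0 °C, hydride entering at the less substituted allyl terminus, gives 12.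

Further compounds
F1 | step 13 | 4-[(3E,7E)-9-bromo-4,8-dimethylnona-3,7-dien-1-yl]-2-(furan-3-ylmethyl)furan | BrC/C(C)=C/CC/C(C)=C/CCc1coc(Cc2ccoc2)c1
F2 | step 13 | (4R)-4-benzyl-3-[(2S,4E,8E)-11-[5-(furan-3-ylmethyl)furan-3-yl]-2-[(4-methoxybenzyl)oxy]-4,8-dimethylundeca-4,8-dienoyl]-1,3-oxazolidin-2-one | O=C1OC[C@@H](Cc2ccccc2)N1C(=O)[C@H](C/C(C)=C/CC/C(C)=C/CCc2coc(Cc3ccoc3)c2)OCc2ccc(OC)cc2
F3 | step 13 | methyl (2S,4E,8E)-11-[5-(furan-3-ylmethyl)furan-3-yl]-2-[(4-methoxybenzyl)oxy]-4,8-dimethylundeca-4,8-dienoate | COC(=O)[C@H](C/C(C)=C/CC/C(C)=C/CCc1coc(Cc2ccoc2)c1)OCc1ccc(OC)cc1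
F4 | step 13 | methyl (2S,4E,8E)-11-[5-(furan-3-ylmethyl)furan-3-yl]-2-hydroxy-4,8-dimethylundeca-4,8-dienoate | COC(=O)[C@H](C/C(C)=C/CC/C(C)=C/CCc1coc(Cc2ccoc2)c1)O
F5 | step 13 | methyl (2S,4E,8E)-11-[5-(furan-3-ylmethyl)furan-3-yl]-4,8-dimethyl-2-(propanoyloxy)undeca-4,8-dienoate | COC(=O)[C@H](C/C(C)=C/CC/C(C)=C/CCc1coc(Cc2ccoc2)c1)OC(=O)CC
F6 | step 12 | 5-{(2E,6E)-9-[5-(furan-3-ylmethyl)furan-3-yl]-1-hydroxy-2,6-dimethylnona-2,6-dien-1-yl}-4-methoxy-3-methylfuran-2(5H)-one (diastereomer mixture) | COC1=C(C)C(=O)OC1C(O)/C(C)=C/CC/C(C)=C/CCc1coc(Cc2ccoc2)c1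
F7 | step 12 | (5Z)-5-[(2E,6E)-9-[5-(furan-3-ylmethyl)furan-3-yl]-2,6-dimethylnona-2,6-dien-1-ylidene]-4-methoxy-3-methylfuran-2(5H)-one | CC1=C(OC)/C(=C/C(C)=C/CC/C(C)=C/CCc2coc(Cc3ccoc3)c2)OC1=O
F8 | step 7 | tert-butyl{[(2E,6E)-2,6-dimethyl-8-(phenylsulfonyl)octa-2,6-dien-1-yl]oxy}dimethylsilane | CC(C)(C)[Si](C)(C)OC/C(C)=C/CC/C(C)=C/CS(=O)(=O)c1ccccc1
F9 | step 7 | tert-butyl{[(2E,6E)-9-[5-(furan-3-ylmethyl)furan-3-yl]-2,6-dimethyl-8-(phenylsulfonyl)nona-2,6-dien-1-yl]oxy}dimethylsilane (racemic) | CC(C)(C)[Si](C)(C)OC/C(C)=C/CC/C(C)=C/C(Cc1coc(Cc2ccoc2)c1)S(=O)(=O)c1ccccc1
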